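In a one-step world, L + J ⇌ Q + Z, a single equilibrium constant would give the end of the flask. This flask has more steps, so the examination asks whether one number still serves.

L 0.80 M (in portions, 3); J 1.20 M; time 15 d; the portions of L follow each other after 80 min, the first at the start

    L + J ⇌ L.J (K1 = 0.39 L mol⁻¹, k1 = 0.036 L mol⁻¹ h⁻¹)
    L.J ⇌ Q + Z (K2 = 0.27 M, k2 = 1.6 h⁻¹)
    Q ⇌ D (K3 = 0.37, k3 = 0.11 h⁻¹)
    J ⇌ E (K4 = 0.49, k4 = 0.37 h⁻¹)

- conversion of L at 15 d
- amount of Q at 15 d, in percent of the L charged
- amount of L.J at 15 d, in percent of the L charged
- amount of D at 15 d, in percent of the L charged

Is this flask at equilibrium when it is sampled? I expect so. The last portion of L goes in at 2.67 h, earlier than 15 d. The forward half-life of L by the first step, 0.67 d at the charged concentrations, is shorter than 15 d, and the relaxation half-life of Q and D, 0.0709 d, is shorter too.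

Which quantity, then? Pool what interconverts: c_Q+D is Q with D, and c_J+E is J with E. Every Z came with one Q or D, so c_Z equals c_Q+D. At equilibrium the quotient c_Q+D times c_Z over c_L times c_J+E has a fixed value, the pooled constant: multiply the constants of the first two steps, multiply by one plus the third, divide by one plus the fourth, 0.0968.

But L.J hides material. Yes: c_L.J is c_L times c_J+E times 0.262 L mol⁻¹, the first constant over one plus the fourth.

How do you solve it? With f, the fraction of L left. Then c_L is f times the charge, and c_J+E is the charge of J less the L that has gone. These two give c_L.J and c_Q+D, which must return the same f. Trying 0.5 returns 67.5%, and trying 0.7 returns 53.9%.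

And the answer? Interpolating the mismatch linearly gives f = 60.4%, so my conversion is 39.6%. Then c_Q+D is 0.203 M, which makes Q 18.6%, D 6.86% and L.J 14.0% of the L charged. This is thermodynamic control, if the assumption holds.

The forecast gives 39.4% conversion, Q 18.6%, L.J 14% and D 6.9%, holding that “the system sits at full equilibrium”. My conversion stands 0.18 percentage points above the forecast's.

The simulation gives conversion 39.5%, Q 18.6%, L.J 14.0% and D 6.87%.

In this flask 61% of the L stays unbound, and the ways back from L.J to L + J and from D to Q are part of the reason, not the whole of it: against 39.5%, conversion reaches 98.9% without the first and 87.6% without the second. The readings of this flask give the quotient as 0.0968, beside 0.0968. The neighbour flask with 2.0 M of J converts 51.1%, and its readings give the quotient as 0.0968.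

All constants are those of an exercise; the rest is arithmetic.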